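In ring B of the target, the two trans CH2OAc-bearing carbons C2 and C3 lie between the benzylic carbons C1 and C4, both attached to ring A. That 1,2,3,4-array is what an o-quinodimethane of ring A and a fumarate give on cycloaddition, so the plan cuts C1–C2 and C3–C4. In a single operation a benzylated 1-aryl-1,3-dihydrobenzo[c]thiophene 2,2-dioxide loses SO2 and the resulting diene takes up dimenthyl fumarate, which closes ring B and sets C1, C2 and C3. The sulfone is assembled from two benzylated vanillin-type aldehydes by aryllithium addition and sulfide ring closure; afterwards only reduction, acetylation and hydrogenolysis remain.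

Key step: step 8

Remark: O-benzylvanillin and dimenthyl fumarate are taken as catalogue compounds, and the uncatalysed addition to the chosen enantiomer of the menthyl ester is assumed to prefer its Re,Re face only slightly, so the enantiopurity of the product rests on isolating the diastereomerically pure cycloadduct.

Step 1
Reactants: 1 syringaldehyde
Product: 2 4-(benzyloxy)-3,5-dimethoxybenzaldehyde
Conditions: BnBr (1.1 equiv), K2CO3, DMF, 60 °C
Reagents that add atoms: benzyl bromide, BrCc1ccccc1
Why: Williamson ether synthesis, in which the phenoxide made by K2CO3 displaces bromide from the benzylic halide while the aldehyde is untouched.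

Step 2
Reactants: 3 O-benzylvanillin
Product: 4 4-(benzyloxy)-2-bromo-5-methoxybenzaldehyde
Conditions: Br2 (1.05 equiv), NaOAc, AcOH, rt
Reagents that add atoms: bromine, BrBr
Why: Electrophilic aromatic bromination goes to the free position para to the methoxy group (ortho to CHO), as is usual for 3,4-dialkoxybenzaldehydes whose 4-alkoxy group is tied up in conjugation with the aldehyde; the acetate buffer keeps HBr away from the benzyl ether.

Step 3
Reactants: 4 4-(benzyloxy)-2-bromo-5-methoxybenzaldehyde
Product: 5 [4-(benzyloxy)-2-bromo-5-methoxyphenyl]methanol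
Conditions: NaBH4, THF–MeOH, 0 °C
Reagents that add atoms: none
Why: Borohydride reduction of the aldehyde to the benzyl alcohol removes the electrophilic group before metalation and puts the future C4 carbon at the right oxidation level.

Step 4
Reactants: 5 [4-(benzyloxy)-2-bromo-5-methoxyphenyl]methanol; 2 4-(benzyloxy)-3,5-dimethoxybenzaldehyde
Product: 7 [4-(benzyloxy)-3,5-dimethoxyphenyl][5-(benzyloxy)-2-(hydroxymethyl)-4-methoxyphenyl]methanol (racemic), via dilithiated benzyl alkoxide 6 (not isolated)
Conditions: n-BuLi (2.1 equiv), THF, −78 °C; then 2, −78 → 0 °C; H2O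
Reagents that add atoms: none
Why: The first equivalent of n-BuLi makes the lithium alkoxide, the second effects bromine–lithium exchange, and the aryllithium adds 1,2 to aldehyde 2 (organolithium carbonyl addition); the new carbinol centre is racemic, which is immaterial because it becomes sp2 in step 8.

Step 5
Reactants: 7 [4-(benzyloxy)-3,5-dimethoxyphenyl][5-(benzyloxy)-2-(hydroxymethyl)-4-methoxyphenyl]methanol
Product: 8 1-(benzyloxy)-5-{bromo[4-(benzyloxy)-3,5-dimethoxyphenyl]methyl}-4-(bromomethyl)-2-methoxybenzene (racemic)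
Conditions: PBr3 (0.8 equiv), CH2Cl2, 0 °C; crude used at once
Reagents that add atoms: phosphorus tribromide, BrP(Br)Br
Why: Conversion of benzylic alcohols into bromides with PBr3 through phosphite esters, run cold and briefly because the doubly activated benzhydryl position ionises easily.

Step 6
Reactants: 8 1-(benzyloxy)-5-{bromo[4-(benzyloxy)-3,5-dimethoxyphenyl]methyl}-4-(bromomethyl)-2-methoxybenzene
Product: 9 6-(benzyloxy)-1-[4-(benzyloxy)-3,5-dimethoxyphenyl]-5-methoxy-1,3-dihydrobenzo[c]thiophene (racemic)
Conditions: Na2S·9H2O (1.5 equiv), DMF–THF, 0 °C → rt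
Reagents that add atoms: sodium sulfide, [Na+].[Na+].[S-2]
Why: Double nucleophilic substitution by sulfide, in which SN2 attack at the primary benzylic bromide gives a thiolate that closes the five-membered thioether ring at the benzhydryl carbon.

Step 7
Reactants: 9 6-(benzyloxy)-1-[4-(benzyloxy)-3,5-dimethoxyphenyl]-5-methoxy-1,3-dihydrobenzo[c]thiophene
Product: 10 6-(benzyloxy)-1-[4-(benzyloxy)-3,5-dimethoxyphenyl]-5-methoxy-1,3-dihydrobenzo[c]thiophene 2,2-dioxide (racemic)
Conditions: mCPBA (2.2 equiv), CH2Cl2, 0 °C → rt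
Reagents that add atoms: 3-chloroperoxybenzoic acid, OOC(=O)c1cccc(Cl)c1
Why: Peracid oxidation of the sulfide through the sulfoxide to the sulfone, to which the electron-rich arenes and benzyl ethers are inert at this temperature; the racemic C1 centre does not matter.

Step 8
Reactants: 10 6-(benzyloxy)-1-[4-(benzyloxy)-3,5-dimethoxyphenyl]-5-methoxy-1,3-dihydrobenzo[c]thiophene 2,2-dioxide; 11 dimenthyl fumarate (the antipode that favours the (1S,2R,3R)-adduct)
Product: 13 dimenthyl (1S,2R,3R)-7-(benzyloxy)-1-[4-(benzyloxy)-3,5-dimethoxyphenyl]-6-methoxy-1,2,3,4-tetrahydronaphthalene-2,3-dicarboxylate, via (E)-aryl o-quinodimethane 12 (not isolated)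
Conditions: 11 (3 equiv), 1,2-dichlorobenzene, 150–160 °C, Ar purge; chromatography, then crystallisation
Reagents that add atoms: none
Why: Heating expels SO2 from 10 in a thermally allowed cheletropic fragmentation and gives the o-quinodimethane 12 with the aryl group outside (E), since the inside position would collide with the hydrogen of the other methylene terminus; 12 is then captured by the fumarate in a concerted suprafacial [4+2] that regains the aromatic sextet of ring A. The closest known reaction type is the Diels–Alder trapping of aryl-substituted o-quinodimethanes, released from benzo-fused cyclic sulfones, by fumaric esters. Ring B is closed as a six-membered carbocycle by intermolecular cycloaddition, C1–C2 and C3–C4 being formed together. C2 and C3 come out trans because the E geometry of the dienophile is carried over stereospecifically, their absolute sense (2R,3R) follows from bonding to the Re,Re face of the C2-symmetric diester, and C1 is S when the ester on C2 lies outside the diene (exo) so that it ends trans to the outside aryl group. The step therefore needs exo orientation of the aryl-side ester and Re,Re face selectivity: the first is helped by the bulk of a plain menthyl ester beside the twisted aryl ring but is opposed by the usual electronic preference for the inward (cis) mode, and the second is weak without a Lewis acid. For that reason 13 is separated from its isomers by chromatography and crystallisation, the chiral esters making every unwanted isomer a diastereomer, and this separation is what secures the single enantiomer.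

Step 9
Reactants: 13 dimenthyl (1S,2R,3R)-7-(benzyloxy)-1-[4-(benzyloxy)-3,5-dimethoxyphenyl]-6-methoxy-1,2,3,4-tetrahydronaphthalene-2,3-dicarboxylate
Product: 14 [(1S,2R,3R)-7-(benzyloxy)-1-[4-(benzyloxy)-3,5-dimethoxyphenyl]-6-methoxy-1,2,3,4-tetrahydronaphthalene-2,3-diyl]dimethanol
Conditions: LiAlH4 (4 equiv), THF, 0 → 40 °C; Fieser work-up
Reagents that add atoms: none
Why: Hydride reduction of both esters with LiAlH4 gives the diol and releases the auxiliary alcohol, and since C2 and C3 are not enolised under these conditions and C1 is not acidic the three centres are kept.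

Step 10
Reactants: 14 [(1S,2R,3R)-7-(benzyloxy)-1-[4-(benzyloxy)-3,5-dimethoxyphenyl]-6-methoxy-1,2,3,4-tetrahydronaphthalene-2,3-diyl]dimethanol
Product: 15 [(1S,2R,3R)-7-(benzyloxy)-1-[4-(benzyloxy)-3,5-dimethoxyphenyl]-6-methoxy-1,2,3,4-tetrahydronaphthalene-2,3-diyl]bis(methylene) diacetate
Conditions: Ac2O (3 equiv), pyridine, DMAP (cat.), CH2Cl2, rt
Reagents that add atoms: acetic anhydride, CC(=O)OC(C)=O
Why: DMAP-catalysed acylation of the two primary alcohols with acetic anhydride, in which no aryl acetate can form because both phenols are still benzylated.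

Step 11
Reactants: 15 [(1S,2R,3R)-7-(benzyloxy)-1-[4-(benzyloxy)-3,5-dimethoxyphenyl]-6-methoxy-1,2,3,4-tetrahydronaphthalene-2,3-diyl]bis(methylene) diacetate
Product: 16 [(1S,2R,3R)-7-hydroxy-1-(4-hydroxy-3,5-dimethoxyphenyl)-6-methoxy-1,2,3,4-tetrahydronaphthalene-2,3-diyl]bis(methylene) diacetate
Conditions: H2 (1 atm), 10% Pd/C, EtOAc, rt
Reagents that add atoms: none
Why: Catalytic hydrogenolysis of the two aryl benzyl ethers over Pd/C under neutral conditions leaves the alkyl acetates, the methyl ethers and the ring C–C bonds untouched.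

Compound list
1 | syringaldehyde (4-hydroxy-3,5-dimethoxybenzaldehyde) | COc1cc(C=O)cc(OC)c1O | starting material
2 | 4-(benzyloxy)-3,5-dimethoxybenzaldehyde | COc1cc(C=O)cc(OC)c1OCc1ccccc1 | intermediate
3 | O-benzylvanillin (4-(benzyloxy)-3-methoxybenzaldehyde) | COc1cc(C=O)ccc1OCc1ccccc1 | starting material
4 | 4-(benzyloxy)-2-bromo-5-methoxybenzaldehyde | COc1cc(C=O)c(Br)cc1OCc1ccccc1 | intermediate
5 | [4-(benzyloxy)-2-bromo-5-methoxyphenyl]methanol | COc1cc(CO)c(Br)cc1OCc1ccccc1 | intermediate
6 | lithium [4-(benzyloxy)-2-lithio-5-methoxyphenyl]methanolate (formed in the flask) | COc1cc(CO[Li])c([Li])cc1OCc1ccccc1 | intermediate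
7 | [4-(benzyloxy)-3,5-dimethoxyphenyl][5-(benzyloxy)-2-(hydroxymethyl)-4-methoxyphenyl]methanol, racemic | COc1cc(CO)c(cc1OCc1ccccc1)C(O)c1cc(OC)c(OCc2ccccc2)c(OC)c1 | intermediate
8 | 1-(benzyloxy)-5-{bromo[4-(benzyloxy)-3,5-dimethoxyphenyl]methyl}-4-(bromomethyl)-2-methoxybenzene, racemic | COc1cc(CBr)c(cc1OCc1ccccc1)C(Br)c1cc(OC)c(OCc2ccccc2)c(OC)c1 | intermediate
9 | 6-(benzyloxy)-1-[4-(benzyloxy)-3,5-dimethoxyphenyl]-5-methoxy-1,3-dihydrobenzo[c]thiophene, racemic | COc1cc2c(cc1OCc1ccccc1)C(c1cc(OC)c(OCc3ccccc3)c(OC)c1)SC2 | intermediate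
10 | 6-(benzyloxy)-1-[4-(benzyloxy)-3,5-dimethoxyphenyl]-5-methoxy-1,3-dihydrobenzo[c]thiophene 2,2-dioxide, racemic | COc1cc2c(cc1OCc1ccccc1)C(c1cc(OC)c(OCc3ccccc3)c(OC)c1)S(=O)(=O)C2 | intermediate
11 | dimenthyl fumarate, bis(2-isopropyl-5-methylcyclohexyl) (2E)-but-2-enedioate (one enantiomer; menthyl stereochemistry not shown here or in 13) | CC(C)C1CCC(C)CC1OC(=O)/C=C/C(=O)OC1CC(C)CCC1C(C)C | starting material
12 | (E)-o-quinodimethane, 3-(benzyloxy)-5-{(E)-[4-(benzyloxy)-3,5-dimethoxyphenyl]methylidene}-2-methoxy-6-methylidenecyclohexa-1,3-diene (formed in the flask) | COC1=CC(=C)/C(=C/c2cc(OC)c(OCc3ccccc3)c(OC)c2)C=C1OCc1ccccc1 | intermediate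
13 | dimenthyl (1S,2R,3R)-7-(benzyloxy)-1-[4-(benzyloxy)-3,5-dimethoxyphenyl]-6-methoxy-1,2,3,4-tetrahydronaphthalene-2,3-dicarboxylate (aryl, C2 ester and C3 ester mutually trans) | COc1cc2c(cc1OCc1ccccc1)[C@H](c1cc(OC)c(OCc3ccccc3)c(OC)c1)[C@@H](C(=O)OC1CC(C)CCC1C(C)C)[C@H](C(=O)OC1CC(C)CCC1C(C)C)C2 | intermediate
14 | [(1S,2R,3R)-7-(benzyloxy)-1-[4-(benzyloxy)-3,5-dimethoxyphenyl]-6-methoxy-1,2,3,4-tetrahydronaphthalene-2,3-diyl]dimethanol | COc1cc2c(cc1OCc1ccccc1)[C@H](c1cc(OC)c(OCc3ccccc3)c(OC)c1)[C@@H](CO)[C@H](CO)C2 | intermediate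
15 | [(1S,2R,3R)-7-(benzyloxy)-1-[4-(benzyloxy)-3,5-dimethoxyphenyl]-6-methoxy-1,2,3,4-tetrahydronaphthalene-2,3-diyl]bis(methylene) diacetate | COc1cc2c(cc1OCc1ccccc1)[C@H](c1cc(OC)c(OCc3ccccc3)c(OC)c1)[C@@H](COC(C)=O)[C@H](COC(C)=O)C2 | intermediate
16 | [(1S,2R,3R)-7-hydroxy-1-(4-hydroxy-3,5-dimethoxyphenyl)-6-methoxy-1,2,3,4-tetrahydronaphthalene-2,3-diyl]bis(methylene) diacetate | COc1cc2c(cc1O)[C@H](c1cc(OC)c(O)c(OC)c1)[C@@H](COC(C)=O)[C@H](COC(C)=O)C2 | target

Total step count: 11.
Longest linear sequence: 10 steps (3 to 16, steps 2–11); step 1 is a one-step side branch.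

Steps most likely to fail

Step 8. The fumarate may add mainly with the aryl-side ester turned inward, giving 1,2-cis adducts, and with little discrimination between its two faces, so that 13 becomes a minor component among four diastereomers.

Step 5. Ionisation at the electron-rich benzhydryl carbon can be intercepted by the neighbouring hydroxymethyl oxygen, closing a cyclic ether, and the dibromide can hydrolyse before sulfide is introduced. The fallback sets out from alcohol 5 and comes back at sulfide 9, with sulfur installed before the benzhydryl centre exists. PBr3 converts 5 into the benzyl bromide 1-(benzyloxy)-5-bromo-4-(bromomethyl)-2-methoxybenzene F1. 2-Methylpropane-2-thiol and K2CO3 in DMF give the tert-butyl sulfide 1-(benzyloxy)-5-bromo-4-[(tert-butylsulfanyl)methyl]-2-methoxybenzene F2. Bromine–lithium exchange (n-BuLi, THF, −78 °C) and addition to aldehyde 2 give the carbinol [4-(benzyloxy)-3,5-dimethoxyphenyl]{5-(benzyloxy)-2-[(tert-butylsulfanyl)methyl]-4-methoxyphenyl}methanol F3. Acid (TFA or BF3·OEt2, CH2Cl2, 0 °C) ionises the carbinol, sulfur captures the cation in the five-membered ring, and the sulfonium ion sheds its tert-butyl group as isobutene to give 9.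

Step 4. Bromine–lithium exchange on the sparingly soluble lithium alkoxide may be incomplete, or the aryllithium may be consumed by proton transfer or by the butyl bromide formed, leaving reduced arene and unreacted aldehyde. The fallback sets out from aldehyde 4 and comes back at diol 7, masking the aldehyde instead of reducing it first. Ethylene glycol and TsOH (toluene, Dean–Stark) give the acetal 2-[4-(benzyloxy)-2-bromo-5-methoxyphenyl]-1,3-dioxolane F4. n-BuLi (THF, −78 °C) followed by aldehyde 2 gives the hydroxy acetal [4-(benzyloxy)-3,5-dimethoxyphenyl][5-(benzyloxy)-2-(1,3-dioxolan-2-yl)-4-methoxyphenyl]methanol F5. Dilute HCl in THF unmasks the aldehyde, which closes to the lactol 5-(benzyloxy)-3-[4-(benzyloxy)-3,5-dimethoxyphenyl]-6-methoxy-1,3-dihydro-2-benzofuran-1-ol F6. NaBH4 reduces F6 through its open hydroxy aldehyde form to 7.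

Further compounds
F1 | step 5 | 1-(benzyloxy)-5-bromo-4-(bromomethyl)-2-methoxybenzene | COc1cc(CBr)c(Br)cc1OCc1ccccc1
F2 | step 5 | 1-(benzyloxy)-5-bromo-4-[(tert-butylsulfanyl)methyl]-2-methoxybenzene | COc1cc(CSC(C)(C)C)c(Br)cc1OCc1ccccc1
F3 | step 5 | [4-(benzyloxy)-3,5-dimethoxyphenyl]{5-(benzyloxy)-2-[(tert-butylsulfanyl)methyl]-4-methoxyphenyl}methanol, racemic | COc1cc(CSC(C)(C)C)c(cc1OCc1ccccc1)C(O)c1cc(OC)c(OCc2ccccc2)c(OC)c1
F4 | step 4 | 2-[4-(benzyloxy)-2-bromo-5-methoxyphenyl]-1,3-dioxolane | COc1cc(C2OCCO2)c(Br)cc1OCc1ccccc1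
F5 | step 4 | [4-(benzyloxy)-3,5-dimethoxyphenyl][5-(benzyloxy)-2-(1,3-dioxolan-2-yl)-4-methoxyphenyl]methanol, racemic | COc1cc(C2OCCO2)c(cc1OCc1ccccc1)C(O)c1cc(OC)c(OCc2ccccc2)c(OC)c1
F6 | step 4 | 5-(benzyloxy)-3-[4-(benzyloxy)-3,5-dimethoxyphenyl]-6-methoxy-1,3-dihydro-2-benzofuran-1-ol | COc1cc2C(O)OC(c3cc(OC)c(OCc4ccccc4)c(OC)c3)c2cc1OCc1ccccc1
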